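**Retrosynthetic overview**
1. The last step only removes two MOM ethers from the (4R)-tetralone 13; all carbons and the C4 stereocenter are in place after step 8.
2. Key disconnection C3–C4 closes the cyclohexanone ring of the tetralone. C4 is benzylic to the hydroquinone ring and, through C1'–C4' of the naphthalene ring, para to the free 4'-OH, so it is the exocyclic carbon of a latent naphtho-para-quinone methide. C3 lies β to the C1 ketone, so C1–C2–C3 is a homoenolate, masked as a 1-arylcyclopropanol (C1 the carbinol, C2 and C3 the two CH2).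
3. The cyclopropanol comes from a Kulinkovich reaction on a 3-aryl phthalide, a temporary lactone ring that holds C1 and C4 ortho on the hydroquinone ring. The phthalide comes from ortho-magnesiated, MOM-protected methyl gentisate and a 4-silyloxy-8-methoxy-1-naphthaldehyde (C4–C4a bond).
4. The naphthaldehyde comes from 1,5-dimethoxynaphthalene by formylation and demethylation of the one methoxy group that is conjugated with the aldehyde.
5. Ring order: both arene rings are bought; lactone ring (step 5), then cyclopropane (step 6), then tetralone ring (step 8); the first two are temporary.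

Key step: step 8

Remark: the sense of induction of the chiral phosphoric acid in step 8 cannot be predicted with certainty, so the enantiomer of the acid to be used is the one that proves to deliver the (4R) product; tetralone atoms are numbered C1–C8a and naphthalene atoms C1'–C8a' as in the name of the target.

**Step 1**
Reactants: 1 1,5-dimethoxynaphthalene
Product: 2 4,8-dimethoxynaphthalene-1-carbaldehyde
Conditions: POCl3, DMF, toluene, 0 °C → 90 °C; then ice–water
Reagents that add atoms: N,N-dimethylformamide CN(C)C=O (formyl carbon); water O (carbonyl oxygen, on hydrolysis of the iminium salt)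
Why: Vilsmeier–Haack formylation goes para to a methoxy group, the two para positions of the symmetric arene are equivalent, and the formyl group deactivates the product against a second substitution.

**Step 2**
Reactants: 2 4,8-dimethoxynaphthalene-1-carbaldehyde
Product: 3 4-hydroxy-8-methoxynaphthalene-1-carbaldehyde
Conditions: NaSEt (2.5 equiv), DMF, 100 °C; then 1 M HCl
Reagents that add atoms: none
Why: Nucleophilic (SN2) O-demethylation by thiolate should take only the 4-methoxy group, because its aryloxide is a vinylogous carboxylate conjugated with the para formyl group, whereas the peri 8-methoxy group is not conjugated with the aldehyde.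

**Step 3**
Reactants: 3 4-hydroxy-8-methoxynaphthalene-1-carbaldehyde
Product: 4 4-[(tert-butyldimethylsilyl)oxy]-8-methoxynaphthalene-1-carbaldehyde
Conditions: TBSCl, imidazole, DMF, rt
Reagents that add atoms: tert-butyldimethylsilyl chloride CC(C)(C)[Si](C)(C)Cl
Why: Standard phenol silylation; the silyl ether survives the magnesium and titanium reagents, is removed by fluoride without touching MOM ethers, and prevents phenoxide-induced opening of the later lactone.

**Step 4**
Reactants: 5 methyl 2,5-dihydroxybenzoate
Product: 6 methyl 2,5-bis(methoxymethoxy)benzoate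
Conditions: NaH (2.5 equiv), MOMCl (2.5 equiv), DMF, 0 °C → rt
Reagents that add atoms: chloromethyl methyl ether COCCl
Why: Williamson-type O-alkylation of both phenoxides gives MOM ethers that protect the hydroquinone and serve as directing groups for the next metalation.

**Step 5**
Reactants: 6 methyl 2,5-bis(methoxymethoxy)benzoate; 4 4-[(tert-butyldimethylsilyl)oxy]-8-methoxynaphthalene-1-carbaldehyde
Product: 9 rac-3-{4-[(tert-butyldimethylsilyl)oxy]-8-methoxynaphthalen-1-yl}-4,7-bis(methoxymethoxy)-2-benzofuran-1(3H)-one, via arylmagnesium amide 7 (not isolated), via magnesium alkoxide adduct 8 (not isolated)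
Conditions: TMP2Mg·2LiCl (1.2 equiv), THF, −20 °C, 2 h; then 4, −20 °C → rt; aq NH4Cl
Reagents that add atoms: none
Why: Directed ortho-magnesiation should occur at the only C–H flanked by the ester and an OMOM group, 1,2-addition to the aldehyde follows, and the alkoxide lactonises onto the ortho ester to the phthalide; the new stereocenter forms as a racemate, which is irrelevant because it becomes planar in step 8.

**Step 6**
Reactants: 9 rac-3-{4-[(tert-butyldimethylsilyl)oxy]-8-methoxynaphthalen-1-yl}-4,7-bis(methoxymethoxy)-2-benzofuran-1(3H)-one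
Product: 10 rac-1-{2-[{4-[(tert-butyldimethylsilyl)oxy]-8-methoxynaphthalen-1-yl}(hydroxy)methyl]-3,6-bis(methoxymethoxy)phenyl}cyclopropan-1-ol
Conditions: EtMgBr (3.5 equiv, slow addition), Ti(OiPr)4 (0.5 equiv), THF, 0 °C → rt; cold aq NH4Cl
Reagents that add atoms: ethylmagnesium bromide CC[Mg]Br
Why: Kulinkovich cyclopropanation of a lactone, in which the titanacyclopropane formed from EtMgBr and Ti(OiPr)4 acts as a 1,2-dicarbanion toward the lactone carbonyl and gives the 1-arylcyclopropanol while releasing the diaryl carbinol; silyl and MOM ethers are inert.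

**Step 7**
Reactants: 10 rac-1-{2-[{4-[(tert-butyldimethylsilyl)oxy]-8-methoxynaphthalen-1-yl}(hydroxy)methyl]-3,6-bis(methoxymethoxy)phenyl}cyclopropan-1-ol
Product: 11 rac-1-{2-[hydroxy(4-hydroxy-8-methoxynaphthalen-1-yl)methyl]-3,6-bis(methoxymethoxy)phenyl}cyclopropan-1-ol
Conditions: TBAF (1.1 equiv), AcOH (1.1 equiv), THF, 0 °C; used crude
Reagents that add atoms: none
Why: Fluoride cleaves the aryl silyl ether selectively, and the acetic acid buffer keeps the naphthoxide from expelling the benzylic hydroxyl before the catalyst is present.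

**Step 8**
Reactants: 11 rac-1-{2-[hydroxy(4-hydroxy-8-methoxynaphthalen-1-yl)methyl]-3,6-bis(methoxymethoxy)phenyl}cyclopropan-1-ol
Product: 13 (4R)-4-(4-hydroxy-8-methoxynaphthalen-1-yl)-5,8-bis(methoxymethoxy)-3,4-dihydronaphthalen-1(2H)-one, via para-quinone methide 12 (not isolated)
Conditions: 3,3'-bis(2,4,6-triisopropylphenyl)-1,1'-binaphthyl-2,2'-diyl hydrogen phosphate (10 mol%) of the appropriate hand, 5 Å MS, toluene (0.02 M), 0 °C → rt
Reagents that add atoms: none
Why: Proposed new method: the chiral phosphoric acid should dehydrate the para-hydroxy diaryl carbinol to the (E)-naphtho-para-quinone methide 12 (a temporary dearomatisation of the naphthol ring) and hold it by a hydrogen bond from P–OH to the quinone methide carbonyl while its P=O accepts the cyclopropanol O–H, so that the electron-rich C1–C3 bond of the cyclopropanol adds as a homoenolate to the exocyclic carbon C4 in a 1,6-conjugate addition, the release of about 27 kcal/mol of ring strain giving the C1 ketone and the re-aromatised naphthol in the same event. The closest known reaction types are chiral phosphoric acid-catalysed enantioselective 1,6-additions of carbon nucleophiles to para-quinone methides generated in situ from para-hydroxybenzylic alcohols, and the acid-mediated intramolecular ring-opening attack of cyclopropanols on oxocarbenium ions that gives β-substituted ketones; the combination, a cyclopropanol adding enantioselectively to a quinone methide, is the new element. The cyclohexanone ring closes in a 6-exo-trig mode with respect to the exocyclic C4=C1' bond of 12. The C4 stereocenter is set by the catalyst, whose 3,3'-aryl groups, with the substrate bound at two points, should expose one enantiotopic face of the planar quinone methide to the tethered cyclopropane. The step needs C- over O-alkylation and a single quinone methide geometry: the first should be secured because closure through the cyclopropanol oxygen is reversible under the acid whereas the strain-releasing C–C closure is not, the second because the peri 8'-methoxy group forces the aryl substituent of 12 to the C3' side. The two ortho substituents keep the hydroquinone ring perpendicular to the quinone methide plane, which places the cyclopropane CH2 directly over C4.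

**Step 9**
Reactants: 13 (4R)-4-(4-hydroxy-8-methoxynaphthalen-1-yl)-5,8-bis(methoxymethoxy)-3,4-dihydronaphthalen-1(2H)-one
Product: 14 (4R)-5,8-dihydroxy-4-(4-hydroxy-8-methoxynaphthalen-1-yl)-3,4-dihydronaphthalen-1(2H)-one
Conditions: HCl (3 M in MeOH), THF, 0 °C → rt, argon
Reagents that add atoms: none
Why: Acid-catalysed transacetalisation to dimethoxymethane cleaves both aryl MOM ethers, while the aryl methyl ether, the ketone and the C4 methine, which carries no leaving group and is not enolisable, should be untouched at room temperature.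

**Compound list**
1 | 1,5-dimethoxynaphthalene | COc1cccc2c(OC)cccc12 | starting material
2 | 4,8-dimethoxynaphthalene-1-carbaldehyde | COc1ccc(C=O)c2c(OC)cccc12 | intermediate
3 | 4-hydroxy-8-methoxynaphthalene-1-carbaldehyde | COc1cccc2c(O)ccc(C=O)c12 | intermediate
4 | 4-[(tert-butyldimethylsilyl)oxy]-8-methoxynaphthalene-1-carbaldehyde | COc1cccc2c(O[Si](C)(C)C(C)(C)C)ccc(C=O)c12 | intermediate
5 | methyl 2,5-dihydroxybenzoate | COC(=O)c1cc(O)ccc1O | starting material
6 | methyl 2,5-bis(methoxymethoxy)benzoate | COCOc1ccc(OCOC)c(C(=O)OC)c1 | intermediate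
7 | [2-(methoxycarbonyl)-3,6-bis(methoxymethoxy)phenyl]magnesium 2,2,6,6-tetramethylpiperidide (LiCl adduct, drawn without LiCl; not isolated) | COCOc1ccc(OCOC)c(C(=O)OC)c1[Mg]N1C(C)(C)CCCC1(C)C | intermediate
8 | magnesium alkoxide of methyl 2-[{4-[(tert-butyldimethylsilyl)oxy]-8-methoxynaphthalen-1-yl}(hydroxy)methyl]-3,6-bis(methoxymethoxy)benzoate (racemic; not isolated) | COCOc1ccc(OCOC)c(C(=O)OC)c1C(O[Mg]N1C(C)(C)CCCC1(C)C)c1ccc(O[Si](C)(C)C(C)(C)C)c2cccc(OC)c12 | intermediate
9 | rac-3-{4-[(tert-butyldimethylsilyl)oxy]-8-methoxynaphthalen-1-yl}-4,7-bis(methoxymethoxy)-2-benzofuran-1(3H)-one | COCOc1ccc(OCOC)c2c1C(=O)OC2c1ccc(O[Si](C)(C)C(C)(C)C)c2cccc(OC)c12 | intermediate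
10 | rac-1-{2-[{4-[(tert-butyldimethylsilyl)oxy]-8-methoxynaphthalen-1-yl}(hydroxy)methyl]-3,6-bis(methoxymethoxy)phenyl}cyclopropan-1-ol | COCOc1ccc(OCOC)c(C(O)c2ccc(O[Si](C)(C)C(C)(C)C)c3cccc(OC)c23)c1C1(O)CC1 | intermediate
11 | rac-1-{2-[hydroxy(4-hydroxy-8-methoxynaphthalen-1-yl)methyl]-3,6-bis(methoxymethoxy)phenyl}cyclopropan-1-ol | COCOc1ccc(OCOC)c(C(O)c2ccc(O)c3cccc(OC)c23)c1C1(O)CC1 | intermediate
12 | (E)-4-{[2-(1-hydroxycyclopropyl)-3,6-bis(methoxymethoxy)phenyl]methylidene}-5-methoxynaphthalen-1(4H)-one (aryl group on the C3 side; not isolated) | COc1cccc2C(=O)C=C/C(=C\c3c(OCOC)ccc(OCOC)c3C3(O)CC3)c12 | intermediate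
13 | (4R)-4-(4-hydroxy-8-methoxynaphthalen-1-yl)-5,8-bis(methoxymethoxy)-3,4-dihydronaphthalen-1(2H)-one | COc1cccc2c(O)ccc([C@H]3CCC(=O)c4c(OCOC)ccc(OCOC)c43)c12 | intermediate
14 | (4R)-5,8-dihydroxy-4-(4-hydroxy-8-methoxynaphthalen-1-yl)-3,4-dihydronaphthalen-1(2H)-one | COc1cccc2c(O)ccc([C@H]3CCC(=O)c4c(O)ccc(O)c43)c12 | target

**Step count**
Total: 9 steps. Longest linear sequence: 8 steps (1 → 2 → 3 → 4 → 9 → 10 → 11 → 13 → 14; steps 1, 2, 3, 5, 6, 7, 8, 9).

**Steps most likely to fail**

Step 8 (Proposed new method). The strained C–C bond may not engage the acid-bound quinone methide fast enough, so that material rests in the reversible O-closure manifold or the cyclopropanol opens by protonolysis. The facial discrimination by the catalyst may also be insufficient. The fallback uses known reaction types only; it sets out from 9 and comes back to the route at 13. It keeps the quinone methide electrophile but makes C3 nucleophilic as an aldehyde enamine (aminocatalytic α-alkylation of aldehydes by 1,6-addition to para-quinone methides) and removes the activating formyl group afterwards. 3-Butenylmagnesium bromide (1.1 equiv, THF, −78 °C) should open lactone 9 by single addition to the pentenyl ketone F1 (open form of its lactol). Lemieux–Johnson cleavage (OsO4 cat., NaIO4, 2,6-lutidine, dioxane–water) gives the keto aldehyde F2. TBAF/AcOH (THF, 0 °C) gives the free naphthol F3. (S)-α,α-Diphenylprolinol trimethylsilyl ether (20 mol%) with 4-nitrobenzoic acid in CH2Cl2 should then cyclise F3, after acid-induced dehydration of the carbinol, by intramolecular enamine 1,6-addition to the trans-3-formyl tetralone F4. The catalyst sets C3, the chair-like closure sets C4 trans to it, and the catalyst antipode that gives 4R is used. Tsuji–Wilkinson decarbonylation with RhCl(PPh3)3 (1.1 equiv, PhCN, 130 °C) removes the formyl group and gives 13.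

Step 6. Addition of the titanacyclopropane to the doubly ortho-substituted lactone carbonyl may be slow, with competing plain ethyl addition or deprotonation at the lactone C3–H, and the carbinol may ionise during work-up. The fallback sets out from 9 and comes back to the route at 11, replacing steps 6 and 7. MeLi (1.05 equiv, THF, −78 °C) adds once to the lactone to give the methyl ketone F5 (open form of its lactol). Et3SiOTf/Et3N (CH2Cl2, 0 °C) gives the bis-silylated enol ether F6, in which the carbinol is silylated as well. Simmons–Smith cyclopropanation (Et2Zn, CH2I2, CH2Cl2, 0 °C) of the electron-rich enol ether gives the siloxycyclopropane F7. TBAF/AcOH (THF, 0 °C) removes all three silyl groups and gives 11.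

Step 5. Magnesiation of the electron-rich benzoate may be incomplete or misdirected, and addition of the hindered arylmagnesium to the peri-substituted aldehyde may be sluggish. The fallback sets out from 6 and comes back to the route at 9, using a more strongly directing amide and a more reactive aryllithium. Me2AlNEt2 (from AlMe3 and Et2NH, toluene, 80 °C) converts ester 6 into the diethylamide F8. Directed ortho-lithiation (s-BuLi, TMEDA, THF, −78 °C) between the amide and the 5-OMOM group, followed by addition of aldehyde 4, gives the hydroxy amide F9. This lactonises to 9 with loss of diethylamine on warming in toluene with catalytic camphorsulfonic acid.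

**Further compounds**
F1 | step 8 | rac-1-{2-[{4-[(tert-butyldimethylsilyl)oxy]-8-methoxynaphthalen-1-yl}(hydroxy)methyl]-3,6-bis(methoxymethoxy)phenyl}pent-4-en-1-one | COCOc1ccc(OCOC)c(C(O)c2ccc(O[Si](C)(C)C(C)(C)C)c3cccc(OC)c23)c1C(=O)CCC=C
F2 | step 8 | rac-4-{2-[{4-[(tert-butyldimethylsilyl)oxy]-8-methoxynaphthalen-1-yl}(hydroxy)methyl]-3,6-bis(methoxymethoxy)phenyl}-4-oxobutanal | COCOc1ccc(OCOC)c(C(O)c2ccc(O[Si](C)(C)C(C)(C)C)c3cccc(OC)c23)c1C(=O)CCC=O
F3 | step 8 | rac-4-{2-[hydroxy(4-hydroxy-8-methoxynaphthalen-1-yl)methyl]-3,6-bis(methoxymethoxy)phenyl}-4-oxobutanal | COCOc1ccc(OCOC)c(C(O)c2ccc(O)c3cccc(OC)c23)c1C(=O)CCC=O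
F4 | step 8 | (1R,2R)-1-(4-hydroxy-8-methoxynaphthalen-1-yl)-5,8-bis(methoxymethoxy)-4-oxo-1,2,3,4-tetrahydronaphthalene-2-carbaldehyde (trans) | COc1cccc2c(O)ccc([C@H]3[C@H](C=O)CC(=O)c4c(OCOC)ccc(OCOC)c43)c12
F5 | step 6 | rac-1-{2-[{4-[(tert-butyldimethylsilyl)oxy]-8-methoxynaphthalen-1-yl}(hydroxy)methyl]-3,6-bis(methoxymethoxy)phenyl}ethan-1-one | COCOc1ccc(OCOC)c(C(O)c2ccc(O[Si](C)(C)C(C)(C)C)c3cccc(OC)c23)c1C(C)=O
F6 | step 6 | rac-tert-butyl{[5-methoxy-4-({3,6-bis(methoxymethoxy)-2-[1-(triethylsilyloxy)ethenyl]phenyl}(triethylsilyloxy)methyl)naphthalen-1-yl]oxy}dimethylsilane | COCOc1ccc(OCOC)c(C(O[Si](CC)(CC)CC)c2ccc(O[Si](C)(C)C(C)(C)C)c3cccc(OC)c23)c1C(=C)O[Si](CC)(CC)CC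
F7 | step 6 | rac-tert-butyl{[5-methoxy-4-({3,6-bis(methoxymethoxy)-2-[1-(triethylsilyloxy)cyclopropyl]phenyl}(triethylsilyloxy)methyl)naphthalen-1-yl]oxy}dimethylsilane | COCOc1ccc(OCOC)c(C(O[Si](CC)(CC)CC)c2ccc(O[Si](C)(C)C(C)(C)C)c3cccc(OC)c23)c1C1(O[Si](CC)(CC)CC)CC1
F8 | step 5 | N,N-diethyl-2,5-bis(methoxymethoxy)benzamide | CCN(CC)C(=O)c1cc(OCOC)ccc1OCOC
F9 | step 5 | rac-2-[{4-[(tert-butyldimethylsilyl)oxy]-8-methoxynaphthalen-1-yl}(hydroxy)methyl]-N,N-diethyl-3,6-bis(methoxymethoxy)benzamide | CCN(CC)C(=O)c1c(OCOC)ccc(OCOC)c1C(O)c1ccc(O[Si](C)(C)C(C)(C)C)c2cccc(OC)c12
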